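The vessel is closed, stirred and isothermal, and in it the starting material and two other substrates may each take the coupling partner.

| flask | starting material | coupling partner | second substrate | third substrate | temperature | remark | time |
|---|---|---|---|---|---|---|---|
| cedar | 0.14 M | 0.18 M | 0.10 M | 0.10 M | −5 °C | run made earlier |  |
| oak | 0.24 M | 0.18 M | 0.10 M | 0.10 M | 6 °C | run made earlier |  |
| elm | 0.10 M | 0.20 M | 0.10 M | 0.10 M | −5 °C | run made earlier |  |
| Thursday's | 0.10 M | 0.180 M | 0.100 M | 0.100 M | 0 °C |  | 4.0 min |
| Friday's | 0.20 M | 0.250 M | 0.100 M | 0.100 M | 0 °C |  | 6.0 min |

- cedar (time / min: target / %): 0.333: 3.8; 0.667: 6.4; 1.00: 9.2; 2.00: 14.8; 4.00: 21.1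
- oak (time / min: target / %): 0.833: 13.1; 1.50: 17.3; 2.50: 18.4; 3.00: 17.5; 4.00: 16.5
- elm (time / min: target / %): 0.833: 8.5; 1.50: 14.8; 2.50: 19.8; 3.00: 21.7; 4.00: 25.5

(each reading ± 0.5 percentage points)

- the flask that ends with the higher amount of target, in percent of the starting material charged, or "neither" when 2 percentage points or less lies between them (Thursday's / Friday's / neither)
- final target, as a percentage of the starting material charged, in Thursday's
- final target, as a percentage of the starting material charged, in Friday's

- a species is counted by the starting material in it: one side product counts as two
- the numbers in the tables scatter by 0.5 percentage points (one standard deviation)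
- candidate steps: second substrate + coupling partner -> second product; third substrate + coupling partner -> third product; starting material + coupling partner -> target; starting material + target -> side product

If target forms at a rate k·c(starting material)·c(coupling partner), the starting material is consumed on that path in a pseudo-first-order way, with c(coupling partner) setting its pace. The first reading then gives k as the target fraction divided by time and c(coupling partner), since the charge of starting material cancels.

I try two ways at the same temperature. Cedar's first reading gives 0.634 M⁻¹ min⁻¹, and elm's gives 0.510 M⁻¹ min⁻¹, which is lower. They part, so one cheats. Cedar's second reading, at 0.667 min, gives 0.533 M⁻¹ min⁻¹, close to elm's, so within cedar itself the value falls as the chord lengthens, and I take the long chord to be the cheat, as it averages over a flask already thinning, though scatter may account for part of the gap. I keep cedar's value, with its scatter of 0.5 percentage points on 3.8%.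

Oak's first reading, on elm's chord, gives 0.874 M⁻¹ min⁻¹. Since 0 °C lies roughly midway between the two temperatures, I scale cedar's value by the square root of oak's over elm's, reading that ratio as temperature although the charges of oak and elm differ too, and get 0.830 M⁻¹ min⁻¹.

My measure is the turn time, ln(2) over k·c(coupling partner), which at the charge is 4.64 min for Thursday's, against 4.0 min, and 3.34 min for Friday's, against 6.0 min. At charged c(coupling partner), that path would turn 45.0% and 71.2% respectively.

But turnover is not target. Oak, charged with 0.24 M of starting material, reads 18.4% at 2.50 min and then 16.5% at 4.00 min, so target is being lost in oak, and Friday's is charged with 0.20 M against 0.10 M in Thursday's. I reckon no final figure here and commit by judgement to a near tie.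

The forecast says Friday's, with 26% for Thursday's and 30% for Friday's: “Friday is probably higher, though not by much.”

The flasks give 27.5% in Thursday's and 28.0% in Friday's, so the answer is neither.

    second substrate + coupling partner → second product (k = 1.90 M⁻¹ min⁻¹, Ea = 58.0 kJ mol⁻¹)
    third substrate + coupling partner → third product (k = 0.460 M⁻¹ min⁻¹, Ea = 65.0 kJ mol⁻¹)
    starting material + coupling partner → target (k = 0.930 M⁻¹ min⁻¹, Ea = 52.0 kJ mol⁻¹)
    starting material + target → side product (k = 1.10 M⁻¹ min⁻¹, Ea = 43.0 kJ mol⁻¹)
    (constants at 0 °C)

In Friday's, c(coupling partner) stands at 23.6% of its charge at the end, which stretches my turn time from 3.34 min to 14.2 min. In Friday's, target is made 3.33 times as fast as it is used up at 1.42 min, but 0.893 times at 6.00 min, so by the asked time Friday's is losing target.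

With 1.0 M of coupling partner and Friday's other charges, the turn time at the charge is 0.836 min, which, reckoned with c(coupling partner) held there, gives 0.691% of the starting material left after 6.0 min. The computed neighbour holds 0.828% of it, with target at 76.9%.

(The runs are simulated for an exercise; noise was put on by code.)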